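Atom numbers C1–C14 are those of the target throughout. Nothing in this proposal has been run; every outcome is an expectation.

## The problem

The target is a cage: a bicyclo[3.3.1]nonane-2,4,9-trione (C1–C9) whose C3 and C7 are tied by the two-carbon bridge C10–C11 (a homoadamantane skeleton), with a gem-dimethylcyclopentane (C3, C11–C14) fused on the C3–C11 bond. Bridgehead C5 carries a geranyl chain and bridgehead C1 a benzoyl group. Five carbons are fully substituted (C1, C3, C5, C8, C12), and the C4 carbonyl lies between two of them, so the bonds around C3 and C5 are the hard ones to make.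

There are five stereocentres (C1, C3, C5, C7, C11). The cage admits only one arrangement of C1, C3 and C5 once C7 and C11 are fixed, so the real task is C11 in absolute terms and C7 relative to C11. That relationship is 1,3 across C10 and acyclic until the cage closes. It can be corrected only while C7 is next to a carbonyl group.

Two groups restrict the choice of reagents. The geranyl chain has two trisubstituted alkenes, which rule out hydrogenation, ozonolysis and free carbocations. The non-enolisable 1,3,5-triketone (C2, C4, C9) is opened by hydroxide, alkoxide or hydride (retro-Claisen), so reductions and ester cleavages must precede the cage, and the benzoyl group should come last.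

The feature that makes the key step possible is ring C5–C6–C7–C8–C1–C9. It is a cyclohexanone with the C7 side chain para to the C9 oxygen and two methyl groups on C8 next to C1. With C9 as a silyl enol ether and a carbonyl placed temporarily on C10, this ring is the adduct of a 2-silyloxybutadiene (C1=C9–C5=C6) and a β,β-dimethyl enone (C7=C8, C10=O).

## Retrosynthesis

**C1–benzoyl bond (28 to 27).** The benzoyl group is removed first. It is a fourth electrophilic carbonyl that would not survive the thiolate and hydride steps, and in an open precursor it would turn C1 into an enolised β-diketone that acylates on oxygen. Trione 27 has a single acidic C–H, the bridgehead C1–H between C2=O and C9=O. The forward step must deprotonate this position in a rigid cage and capture the anion on carbon; O-acylation would need a bridgehead alkene and is not available.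

**C4–C5 and C2–C1 (27 to 24, through 25 and 26).** Both carbonyl carbons are left on C3, so C3 is already quaternary before the cage closes and no acylation at C3 is needed later. Cutting C3–C2 and C3–C4 instead would ask for two acylations of a hindered cyclopentane carbon. The cut gives a cyclohexene silyl enol ether (C9=C5) and a cyclopentane-1,1-dicarboxylic acid joined only through C10, and takes the stereocentre count from five to two. The forward reaction is an intramolecular Effenberger-type double C-acylation: the enol carbon C5 must attack an acid chloride that sits on a quaternary carbon, and the second closure must go to C1 and not to the C9 oxygen.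

**Oxidation-level changes (24 back to 18, through 23, 22 and 20).** Diacid 24 comes from diester 23. The C10 methylene of 23 is written back to a ketone, because only a carbonyl on C10 activates C7=C8 for the cycloaddition. Reduction of a γ-keto ester that has an ester cis on C3 will close a lactone. The plan accepts this: lactone 20 is opened by hydroxide, the alkoxide is trapped as xanthate while the acid is a carboxylate, and methylation restores the diester in 22. Radical C–O cleavage gives 23 without touching C7 or the alkenes.

**C6–C7 and C1–C8 (18 to 17 and 10).** This is the key cut. It divides the molecule into two fragments of similar size, builds the gem-dimethyl carbon C8 without any enolate alkylation, and leaves the enol silane at C9=C5 where the cage closure needs it. Cutting C5–C6 and C7–C8 of the same ring would need a far less accessible diene. The precursors are an achiral diene and a cyclopentane with one stereocentre. The forward reaction must overcome the low reactivity of a β,β-disubstituted enone, spare the geranyl alkenes, and choose one face of the alkene under the influence of C11.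

**C10–C7 and the C10 carboxyl (10 to 8 to 7).** The enone is cut at the acyl–vinyl bond to acid 8, and the carboxyl of 8 is traced to the vinyl group of 7. This avoids enolate chemistry on a γ-keto diester, which would undergo intramolecular Claisen condensation, and avoids an allylic alkoxide beside the esters. The forward steps are an oxidative alkene cleavage and an acyl substitution on a hindered acid chloride.

**C3–C11 (7 to 6, then 5, 3 and 4; 3 from 2 and 1).** The ring is opened at the bond between the malonate carbon and the stereocentre. An intramolecular allylic alkylation makes this bond, sets C11 by catalyst control, and delivers the vinyl group in one step; conjugate addition to a cyclopentenecarboxylate beside a quaternary carbon is less well supported. Carbonate 6 comes from malonate 5 by cross-metathesis, and 5 from iodide 3 and dimethyl malonate 4; 3 goes back through alcohol 2 to commercial ester 1.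

**Diene (17 to 16 to 13, then 11 and 12).** The diene is the enol silane of α-methylene ketone 16. The methylene group is traced to the carboxyl carbon of β-keto ester 13 (decarboxylative Mannich methylenation), and 13 to geranyl bromide 11 and methyl acetoacetate 12. The E-alkene of the geranyl unit is bought, not made.

## Roads not taken

**Alternative 1:** The cut is at C7–C10 and C1–C8 of the C10-hydroxy cage A2. The precursor A1 is a dearomatised benzoyl trione with geranyl and prenyl groups on C5 and a 2-formyl-3,3-dimethylcyclopentane spiro-fused at C3. In the forward step a Lewis acid activates the C10 aldehyde, the prenyl alkene attacks through C7 (seven-membered ring), and the tertiary C8 cation is trapped by enol carbon C1.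
- Merits: two rings and two C–C bonds form in one step, and the benzoyl group is present from the start, so no bridgehead acylation is needed. In these respects it is better than the chosen plan.
- Weak points: A1 needs three stereocentres (C3, C5, C11) set in an open trione, including a C5 that bears two similar allyl groups. The cation can be intercepted by either geranyl alkene or by an enol oxygen (cyclic enol ether) instead of C1. The first closure is a seven-membered Prins reaction. The C10 hydroxyl of A2 must then be removed next to a retro-Claisen-prone triketone.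
- Comparison: the chosen plan is longer at the end, but no cation is generated in the presence of the geranyl chain, the quaternary carbons form with predictable regiochemistry, and C10 is deoxygenated before the triketone exists.

**Alternative 2:** The cut is at C12–C13 and C14–C3 of cyclopentane A5. The precursors are the chiral-pool donor–acceptor cyclopropane A3 and ketene dithioacetal A4. A Lewis acid opens the C3–C12 bond of A3 to a tertiary cation and a malonate anion, which add across A4.
- Merits: C11 and the gem-dimethyl group come from the chiral pool with no asymmetric catalyst, and two ring bonds form at once. In these respects it equals or betters steps 1–5 of the chosen route.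
- Weak points: it solves only the cyclopentane. The tertiary cation can lose a proton to an isopropenyl group before it is captured. The dithioketal at C14 must be reduced away, and the silyloxymethyl group on C11 still has to be oxidised and extended to the enone.
- Comparison: the chosen allylic alkylation delivers a vinyl group that is one oxidation from the C10 acid, with no sulfur to remove. Its weakness is the hindered allyl terminus, which A3 does not have.

**Alternative 3:** The cut is at C4–C5, a temporary C3–C9 bond and C3–C14 of cyclobutanone A7. The precursor A6 is a 2-diazo-4,4-dimethylcyclohexanone attached through C10 to the same cyclohexene enol silane as in 23. Photolysis expels nitrogen, C14 migrates (ring contraction), and the ketene adds to the enol ether.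
- Merits: a ketene cycloaddition is a more forceful way to join C4 to the fully substituted C5 than acylation by an α-quaternary acid chloride, and it makes C3 quaternary in the same event. On this bond it is stronger than step 16.
- Weak points: A7 lacks C2, so after the C3–C9 bond is cut a further acylation at C3 and a closure to C1 are needed. The carbene can undergo 1,2-hydrogen shift from C11. Diazo transfer must be regioselective. A6 still needs a cycloaddition like step 11 to build its cyclohexene.
- Comparison: the chosen plan has both C2 and C4 on C3 before closure and reaches 27 in one operation from 24; it pays for this with a harder C4–C5 bond formation.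

Key step: step 11

Assumption: the sense of induction in step 5 follows that of the unsubstituted malonate cyclisation, and the ligand antipode that gives (R)-7 is used; C10 is carried as an epimer mixture in 19–22 because it ends as CH2.

## Route

Step 1
Reactants: 1 methyl 3,3-dimethylpent-4-enoate
Product: 2 3,3-dimethylpent-4-en-1-ol
Conditions: LiAlH4, Et2O, 0 °C → rt
Reagents that add atoms: none
Why: Hydride reduction of an ester to the primary alcohol; the isolated vinyl group is inert.

Step 2
Reactants: 2 3,3-dimethylpent-4-en-1-ol
Product: 3 5-iodo-3,3-dimethylpent-1-ene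
Conditions: PPh3, I2, imidazole, CH2Cl2, 0 °C → rt
Reagents that add atoms: iodine, [I][I]
Why: Appel-type iodination of an unhindered primary alcohol; the quaternary carbon is two atoms away, so SN2 displacement of the phosphonium is not retarded.

Step 3
Reactants: 3 5-iodo-3,3-dimethylpent-1-ene; 4 dimethyl malonate
Product: 5 dimethyl 2-(3,3-dimethylpent-4-en-1-yl)propanedioate
Conditions: NaH, 4 (excess), THF/DMF, 0 → 60 °C
Reagents that add atoms: none
Why: Malonate alkylation with a primary iodide; excess malonate suppresses dialkylation.

Step 4
Reactants: 5 dimethyl 2-(3,3-dimethylpent-4-en-1-yl)propanedioate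
Product: 6 dimethyl 2-[(4E)-6-(methoxycarbonyloxy)-3,3-dimethylhex-4-en-1-yl]propanedioate
Conditions: (Z)-MeO2COCH2CH=CHCH2OCO2Me (3 equiv), second-generation Grubbs catalyst RuCl2(=CHPh)(PCy3)(H2IMes) (5 mol %), CH2Cl2, 40 °C
Reagents that add atoms: (Z)-but-2-ene-1,4-diyl dimethyl dicarbonate, COC(=O)OC/C=C\COC(=O)OC
Why: Olefin cross-metathesis; a vinyl group on a quaternary carbon does not homodimerise and couples with the reactive allylic partner to give mainly the E-alkene.

Step 5
Reactants: 6 dimethyl 2-[(4E)-6-(methoxycarbonyloxy)-3,3-dimethylhex-4-en-1-yl]propanedioate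
Product: 7 dimethyl (2R)-2-ethenyl-3,3-dimethylcyclopentane-1,1-dicarboxylate
Conditions: [Ir(cod)Cl]2 (2 mol %), binaphthol-derived N,N-bis(1-phenylethyl)phosphoramidite (4 mol %, one enantiomer), TBD (8 mol %), THF, rt → 50 °C
Reagents that add atoms: none
Why: Iridium-catalysed intramolecular asymmetric allylic alkylation; the carbonate ionises to an allyl–iridium complex, the released methoxide deprotonates the malonate, and 5-exo attack at the substituted allyl terminus forms C3–C11. C11 is set by the chiral ligand.

Step 6
Reactants: 7 dimethyl (2R)-2-ethenyl-3,3-dimethylcyclopentane-1,1-dicarboxylate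
Product: 8 (1R)-2,2-bis(methoxycarbonyl)-5,5-dimethylcyclopentane-1-carboxylic acid
Conditions: RuCl3·xH2O (cat.), NaIO4, CCl4/MeCN/H2O, rt
Reagents that add atoms: sodium periodate, [Na+].[O-]I(=O)(=O)=O; water, O
Why: Ruthenium tetroxide cleavage of a terminal alkene to the carboxylic acid; C11 has no enolisable partner under these conditions and keeps its configuration.

Step 7
Reactants: 8 (1R)-2,2-bis(methoxycarbonyl)-5,5-dimethylcyclopentane-1-carboxylic acid
Product: 10 dimethyl (2R)-3,3-dimethyl-2-(3-methylbut-2-enoyl)cyclopentane-1,1-dicarboxylate, via acid chloride 9 (not isolated)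
Conditions: (COCl)2, DMF (cat.), CH2Cl2, 0 °C → rt; then Me2C=CHMgBr, CuBr·SMe2 (1:1), THF, −78 → −30 °C
Reagents that add atoms: 2-methylprop-1-enylmagnesium bromide, CC(C)=C[Mg]Br (oxalyl chloride, ClC(=O)C(=O)Cl, supplies only the chlorine of 9)
Why: Acyl substitution of an acid chloride by an alkenylcopper reagent, which stops at the ketone and leaves the esters alone; no amine base is present, so C11 is not epimerised through a ketene.

Step 8
Reactants: 11 geranyl bromide; 12 methyl acetoacetate
Product: 13 methyl (4E)-2-acetyl-5,9-dimethyldeca-4,8-dienoate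
Conditions: NaH, 12 (excess), THF, 0 °C → rt
Reagents that add atoms: none
Why: C-alkylation of the acetoacetate anion by an allylic bromide with retention of the E-alkene.

Step 9
Reactants: 13 methyl (4E)-2-acetyl-5,9-dimethyldeca-4,8-dienoate
Product: 16 (5E)-6,10-dimethyl-3-methylideneundeca-5,9-dien-2-one, via keto acid 14 (not isolated), via Mannich acid 15 (not isolated)
Conditions: KOH, MeOH/H2O, rt; then Et2NH·HCl, 37 % aq. HCHO, rt → 40 °C
Reagents that add atoms: formaldehyde, C=O
Why: Saponification followed by decarboxylative Mannich methylenation; the aminomethylated β-keto acid loses CO2 and diethylamine together, which places the methylene group regiospecifically on the former ester carbon.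

Step 10
Reactants: 16 (5E)-6,10-dimethyl-3-methylideneundeca-5,9-dien-2-one
Product: 17 tert-butyl{[(5E)-6,10-dimethyl-3-methylideneundeca-1,5,9-trien-2-yl]oxy}dimethylsilane
Conditions: TBSOTf, Et3N, CH2Cl2, 0 °C
Reagents that add atoms: tert-butyldimethylsilyl trifluoromethanesulfonate, CC(C)(C)[Si](C)(C)OS(=O)(=O)C(F)(F)F
Why: Soft enolisation and O-silylation of a methyl ketone; the methyl group is the only alpha position with hydrogen, so the cross-conjugated 2-silyloxydiene forms.

Step 11
Reactants: 17 tert-butyl{[(5E)-6,10-dimethyl-3-methylideneundeca-1,5,9-trien-2-yl]oxy}dimethylsilane; 10 dimethyl (2R)-3,3-dimethyl-2-(3-methylbut-2-enoyl)cyclopentane-1,1-dicarboxylate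
Product: 18 dimethyl (2R)-2-{(1R)-4-(tert-butyldimethylsilyloxy)-3-[(2E)-3,7-dimethylocta-2,6-dienyl]-6,6-dimethylcyclohex-3-ene-1-carbonyl}-3,3-dimethylcyclopentane-1,1-dicarboxylate
Conditions: 17 (2–3 equiv), AlBr3/AlMe3 (10:1, excess over the three carbonyl groups), toluene/CH2Cl2, −20 → 0 °C; Et3N, then aq. NaHCO3
Reagents that add atoms: none
Why: This is a Lewis-acid-promoted normal-demand [4+2] cycloaddition, and the closest known reaction type is the mixed AlBr3/AlMe3-promoted Diels–Alder reaction of 2-silyloxydienes with hindered β,β-disubstituted enones. The silyloxy group on C9 makes C1 the nucleophilic diene terminus, so C1 bonds to the β-carbon C8 and C6 to C7 (acyl group para to C9), whether the bonds form together or as a Mukaiyama–Michael addition followed at once by collapse of the aluminium enolate onto the silyloxyallyl cation. The cyclohexene ring closes in the cycloaddition itself (both new σ bonds are ring bonds; in the stepwise limit the second is a 6-endo closure of C7 onto C6), and the enol silane is left fixed at C9=C5. The only new stereocentre is C7, and it is controlled by C11 through the rotamer about C10–C11: with both ester groups and the ketone bound to aluminium the C3 flank is the larger one, the s-cis enone is expected to turn its alkene arm away from it toward C12, and the face of C7=C8 that then points away from the cyclopentane and the C12 methyl group is open, which gives (R)-C7. Regioselectivity is secured by the C9 silyloxy group outweighing the C5 alkyl group; chemoselectivity over the geranyl alkenes is secured by the much higher nucleophilicity of the diene and by AlMe3, which removes protic acid. C7–H is alpha to the C10 ketone whereas C11–H, between two quaternary carbons, is not enolisable, so a shortfall in facial selectivity can be repaired afterwards without touching C11.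

Step 12
Reactants: 18 Diels–Alder adduct (name as in step 11)
Product: 20 methyl 1-{(1R)-4-(tert-butyldimethylsilyloxy)-3-[(2E)-3,7-dimethylocta-2,6-dienyl]-6,6-dimethylcyclohex-3-en-1-yl}-6,6-dimethyl-3-oxohexahydro-1H-cyclopenta[c]furan-3a-carboxylate (cis-fused lactone; C10 epimers), via hydroxy diester 19 (not isolated)
Conditions: NaBH4, MeOH/THF, 0 °C → rt; then K2CO3 (cat.), MeOH, rt
Reagents that add atoms: none
Why: Borohydride reduction of the ketone; the new C10 hydroxyl always has an ester cis on C3 and closes the five-membered lactone, which is taken as the defined product. C7 stops being epimerisable here.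

Step 13
Reactants: 20 cis-fused lactone ester (name as in step 12)
Product: 22 dimethyl (2R)-2-[{(1R)-4-(tert-butyldimethylsilyloxy)-3-[(2E)-3,7-dimethylocta-2,6-dienyl]-6,6-dimethylcyclohex-3-en-1-yl}(methylsulfanylcarbothioyloxy)methyl]-3,3-dimethylcyclopentane-1,1-dicarboxylate (C10 epimers), via lithium hydroxy carboxylate 21 (not isolated)
Conditions: LiOH·H2O (1.1 equiv), THF/H2O, rt; evaporate, dry; then NaH, CS2, DMF, 0 °C; MeI, 0 °C → rt
Reagents that add atoms: lithium hydroxide, [Li+].[OH-]; carbon disulfide, S=C=S; iodomethane, IC
Why: Lactone saponification, xanthate formation and carboxylate O-methylation in sequence; while the cis carboxyl is a carboxylate it cannot re-lactonise, the alkoxide adds to CS2, and MeI then alkylates sulfur and restores the methyl ester.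

Step 14
Reactants: 22 xanthate diester (name as in step 13)
Product: 23 dimethyl (2R)-2-({(1R)-4-(tert-butyldimethylsilyloxy)-3-[(2E)-3,7-dimethylocta-2,6-dienyl]-6,6-dimethylcyclohex-3-en-1-yl}methyl)-3,3-dimethylcyclopentane-1,1-dicarboxylate
Conditions: Bu3SnH (excess, 0.1 M), AIBN (cat.), toluene, 110 °C
Reagents that add atoms: none
Why: Barton–McCombie deoxygenation; the secondary C10 radical is reduced by the concentrated stannane faster than it can add to the enol ether or the geranyl alkenes, and C7 and C11 are untouched.

Step 15
Reactants: 23 deoxygenated diester (name as in step 14)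
Product: 24 (2R)-2-({(1R)-4-(tert-butyldimethylsilyloxy)-3-[(2E)-3,7-dimethylocta-2,6-dienyl]-6,6-dimethylcyclohex-3-en-1-yl}methyl)-3,3-dimethylcyclopentane-1,1-dicarboxylic acid
Conditions: lithium propane-1-thiolate (n-PrSLi, excess), HMPA, rt → 50 °C; phosphate buffer (pH 4–5), 0 °C
Reagents that add atoms: none
Why: SN2 demethylation of hindered methyl esters by thiolate, which attacks the methyl group and not the shielded carbonyl and leaves the enol silane intact; the acid is used at once.

Step 16
Reactants: 24 diacid enol silane (name as in step 15)
Product: 27 des-benzoyl cage trione (the target with hydrogen on C1 in place of benzoyl), via diacid chloride 25 (not isolated), via keto acid chloride 26 (not isolated)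
Conditions: Me2C=C(Cl)NMe2 (2.2 equiv), CH2Cl2, 0 °C → rt; dilute to 0.005 M; MgBr2·OEt2, then i-Pr2NEt, rt
Reagents that add atoms: none
Why: Intramolecular Effenberger-type double C-acylation; the enol silane carbon C5 attacks the acid chloride trans to C10 with loss of TBSCl (C4–C5), then magnesium-mediated soft enolisation of the C9 ketone toward C1, its only remaining alpha position, closes C1–C2. C5, C3 and C1 are set by the tether through C10, which can only reach one face of the ring.

Step 17
Reactants: 27 des-benzoyl cage trione
Product: 28 CNP0168637.1 (target)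
Conditions: lithium 2,2,6,6-tetramethylpiperidide (LiTMP), THF, −78 °C; PhCOCl, −78 → −40 °C
Reagents that add atoms: benzoyl chloride, O=C(Cl)c1ccccc1
Why: Bridgehead deprotonation and acylation, as used on bicyclo[3.3.1]nonane triones; C1–H is the only acidic hydrogen and is flanked by two carbonyl groups, and acylation must occur on carbon with retention because an enol ester would need a bridgehead alkene.

## Compound list

1 | methyl 3,3-dimethylpent-4-enoate | COC(=O)CC(C)(C)C=C | starting material
2 | 3,3-dimethylpent-4-en-1-ol | OCCC(C)(C)C=C | intermediate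
3 | 5-iodo-3,3-dimethylpent-1-ene | ICCC(C)(C)C=C | intermediate
4 | dimethyl malonate | COC(=O)CC(=O)OC | starting material
5 | dimethyl 2-(3,3-dimethylpent-4-en-1-yl)propanedioate | COC(=O)C(CCC(C)(C)C=C)C(=O)OC | intermediate
6 | dimethyl 2-[(4E)-6-(methoxycarbonyloxy)-3,3-dimethylhex-4-en-1-yl]propanedioate | COC(=O)OC/C=C/C(C)(C)CCC(C(=O)OC)C(=O)OC | intermediate
7 | dimethyl (2R)-2-ethenyl-3,3-dimethylcyclopentane-1,1-dicarboxylate | C=C[C@@H]1C(C)(C)CCC1(C(=O)OC)C(=O)OC | intermediate
8 | (1R)-2,2-bis(methoxycarbonyl)-5,5-dimethylcyclopentane-1-carboxylic acid | OC(=O)[C@@H]1C(C)(C)CCC1(C(=O)OC)C(=O)OC | intermediate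
9 | dimethyl (2R)-2-(chlorocarbonyl)-3,3-dimethylcyclopentane-1,1-dicarboxylate | ClC(=O)[C@@H]1C(C)(C)CCC1(C(=O)OC)C(=O)OC | intermediate (not isolated)
10 | dimethyl (2R)-3,3-dimethyl-2-(3-methylbut-2-enoyl)cyclopentane-1,1-dicarboxylate (dienophile) | CC(C)=CC(=O)[C@@H]1C(C)(C)CCC1(C(=O)OC)C(=O)OC | intermediate
11 | geranyl bromide | CC(C)=CCC/C(C)=C/CBr | starting material
12 | methyl acetoacetate | CC(=O)CC(=O)OC | starting material
13 | methyl (4E)-2-acetyl-5,9-dimethyldeca-4,8-dienoate (racemic) | CC(C)=CCC/C(C)=C/CC(C(C)=O)C(=O)OC | intermediate
14 | (4E)-2-acetyl-5,9-dimethyldeca-4,8-dienoic acid | CC(C)=CCC/C(C)=C/CC(C(C)=O)C(=O)O | intermediate (not isolated)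
15 | (4E)-2-acetyl-2-[(diethylamino)methyl]-5,9-dimethyldeca-4,8-dienoic acid | CC(C)=CCC/C(C)=C/CC(CN(CC)CC)(C(C)=O)C(=O)O | intermediate (not isolated)
16 | (5E)-6,10-dimethyl-3-methylideneundeca-5,9-dien-2-one | CC(C)=CCC/C(C)=C/CC(=C)C(C)=O | intermediate
17 | tert-butyl{[(5E)-6,10-dimethyl-3-methylideneundeca-1,5,9-trien-2-yl]oxy}dimethylsilane (diene) | CC(C)=CCC/C(C)=C/CC(=C)C(=C)O[Si](C)(C)C(C)(C)C | intermediate
18 | dimethyl (2R)-2-{(1R)-4-(tert-butyldimethylsilyloxy)-3-[(2E)-3,7-dimethylocta-2,6-dienyl]-6,6-dimethylcyclohex-3-ene-1-carbonyl}-3,3-dimethylcyclopentane-1,1-dicarboxylate | CC(C)=CCC/C(C)=C/CC1=C(O[Si](C)(C)C(C)(C)C)CC(C)(C)[C@@H](C1)C(=O)[C@@H]1C(C)(C)CCC1(C(=O)OC)C(=O)OC | intermediate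
19 | C10 alcohol of 18 (hydroxy diester, C10 epimers) | CC(C)=CCC/C(C)=C/CC1=C(O[Si](C)(C)C(C)(C)C)CC(C)(C)[C@@H](C1)C(O)[C@@H]1C(C)(C)CCC1(C(=O)OC)C(=O)OC | intermediate (not isolated)
20 | cis-fused γ-lactone between the C10 oxygen and the cis carboxyl on C3, the trans methyl ester retained (C10 epimers) | CC(C)=CCC/C(C)=C/CC1=C(O[Si](C)(C)C(C)(C)C)CC(C)(C)[C@@H](C1)C2OC(=O)[C@@]3(C(=O)OC)CCC(C)(C)[C@@H]23 | intermediate
21 | lithium carboxylate of the opened lactone (carboxylate cis to C10, methyl ester trans, free C10 hydroxyl) | CC(C)=CCC/C(C)=C/CC1=C(O[Si](C)(C)C(C)(C)C)CC(C)(C)[C@@H](C1)C(O)[C@@H]1C(C)(C)CC[C@]1(C(=O)OC)C(=O)[O-].[Li+] | intermediate (not isolated)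
22 | S-methyl xanthate of 19 (C10 epimers) | CC(C)=CCC/C(C)=C/CC1=C(O[Si](C)(C)C(C)(C)C)CC(C)(C)[C@@H](C1)C(OC(=S)SC)[C@@H]1C(C)(C)CCC1(C(=O)OC)C(=O)OC | intermediate
23 | dimethyl (2R)-2-({(1R)-4-(tert-butyldimethylsilyloxy)-3-[(2E)-3,7-dimethylocta-2,6-dienyl]-6,6-dimethylcyclohex-3-en-1-yl}methyl)-3,3-dimethylcyclopentane-1,1-dicarboxylate | CC(C)=CCC/C(C)=C/CC1=C(O[Si](C)(C)C(C)(C)C)CC(C)(C)[C@@H](C1)C[C@@H]1C(C)(C)CCC1(C(=O)OC)C(=O)OC | intermediate
24 | the corresponding (2R)-cyclopentane-1,1-dicarboxylic acid | CC(C)=CCC/C(C)=C/CC1=C(O[Si](C)(C)C(C)(C)C)CC(C)(C)[C@@H](C1)C[C@@H]1C(C)(C)CCC1(C(=O)O)C(=O)O | intermediate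
25 | the corresponding 1,1-dicarbonyl dichloride | CC(C)=CCC/C(C)=C/CC1=C(O[Si](C)(C)C(C)(C)C)CC(C)(C)[C@@H](C1)C[C@@H]1C(C)(C)CCC1(C(=O)Cl)C(=O)Cl | intermediate (not isolated)
26 | bicyclic keto acid chloride: C4–C5 closed, C9 ketone, C1 as CH2, C2 as COCl on C3 | CC(C)=CCC/C(C)=C/C[C@@]12C[C@H](C(C)(C)CC2=O)C[C@@H]3C(C)(C)CC[C@]3(C1=O)C(=O)Cl | intermediate (not isolated)
27 | des-benzoyl cage trione (C1–H) | CC(C)=CCC/C(C)=C/C[C@@]12C[C@H]3C[C@@H]4C(C)(C)CC[C@]4(C1=O)C(=O)[C@@H](C2=O)C3(C)C | intermediate
28 | CNP0168637.1 | CC(C)=CCC/C(C)=C/C[C@@]12C[C@H]3C[C@@H]4C(C)(C)CC[C@]4(C1=O)C(=O)[C@@](C(=O)c1ccccc1)(C2=O)C3(C)C | target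

## Step count and least certain steps

Total: 17 steps. Longest linear sequence: 14 steps (steps 1–7 and 11–17); the diene branch (steps 8–10) is three steps.

**Step 11 (key step).** The most likely failure is poor π-facial discrimination at C7. C11 acts on the alkene across the C10 carbonyl, both of its flanks are quaternary, and the rotamer model may not hold if the esters are not fully complexed. The fallback replaces kinetic control by thermodynamic recycling. It sets out from 10 and 17, with the cycloaddition run for conversion only. The C7-epimeric adduct F1 is separated from 18 and equilibrated with DBU (toluene, 60 °C); only C7–H can enolise, so C11 is safe. The regenerated mixture is separated again, and the route is rejoined at 18.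

**Step 16.** The most likely failure is slow C-acylation at the tetrasubstituted enol carbon C5 by an acid chloride that itself sits on a quaternary carbon. Oligomerisation, loss of the enol silane, or O-acylation in the second closure could then take over. The fallback swaps acylation for aldol addition followed by oxidation and sets out from 23.
- i-Bu2AlH (toluene, −78 °C) gives the dialdehyde F2.
- TiCl4 (CH2Cl2, −78 °C) closes C4–C5 by Mukaiyama aldol addition to the hydroxy keto aldehyde F3.
- TiCl4/i-Pr2NEt then closes C1–C2 to the cage diol F4.
- Dess–Martin periodinane oxidises both carbinols, and the route is rejoined at 27.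

**Step 17.** The most likely failure is slow capture of the non-planar bridgehead anion, which sits beside the C8 methyl groups, by the bulky benzoyl chloride; proton return would then regenerate 27. The fallback uses a smaller electrophile and an extra oxidation. From 27, LiTMP and then benzaldehyde give the bridgehead carbinol F5, and Dess–Martin periodinane converts F5 into 28.

**Step 5.** The most likely failure is slow ionisation and attack at an allyl terminus that carries a quaternary carbon, giving low conversion or eroded enantioselectivity. The fallback gives up asymmetric catalysis for resolution. From 6, Pd(PPh3)4 (THF, rt) gives the racemic vinylcyclopentane F6. The conditions of step 6 turn it into the racemic acid F7. Crystallisation with one enantiomer of 1-phenylethylamine (whichever serves better) gives the salt F8 of the (1R)-acid. Acidification releases 8, where the route is rejoined.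

Further compounds
F1 | step 11 | dimethyl (2R)-2-{(1S)-4-(tert-butyldimethylsilyloxy)-3-[(2E)-3,7-dimethylocta-2,6-dienyl]-6,6-dimethylcyclohex-3-ene-1-carbonyl}-3,3-dimethylcyclopentane-1,1-dicarboxylate (C7 epimer of 18) | CC(C)=CCC/C(C)=C/CC1=C(O[Si](C)(C)C(C)(C)C)CC(C)(C)[C@H](C1)C(=O)[C@@H]1C(C)(C)CCC1(C(=O)OC)C(=O)OC
F2 | step 16 | (2R)-2-({(1R)-4-(tert-butyldimethylsilyloxy)-3-[(2E)-3,7-dimethylocta-2,6-dienyl]-6,6-dimethylcyclohex-3-en-1-yl}methyl)-3,3-dimethylcyclopentane-1,1-dicarbaldehyde | CC(C)=CCC/C(C)=C/CC1=C(O[Si](C)(C)C(C)(C)C)CC(C)(C)[C@@H](C1)C[C@@H]1C(C)(C)CCC1(C=O)C=O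
F3 | step 16 | bicyclic hydroxy keto aldehyde (C4–C5 closed, C4 carbinol, C9 ketone, C2 as CHO on C3) | CC(C)=CCC/C(C)=C/C[C@@]12C[C@H](C(C)(C)CC2=O)C[C@@H]3C(C)(C)CC[C@]3(C1O)C=O
F4 | step 16 | cage diol (27 with hydroxyl groups at C2 and C4 in place of the carbonyl groups) | CC(C)=CCC/C(C)=C/C[C@@]12C[C@H]3C[C@@H]4C(C)(C)CC[C@]4(C1O)C(O)[C@@H](C2=O)C3(C)C
F5 | step 17 | bridgehead carbinol (target with CH(OH)Ph on C1 in place of benzoyl) | CC(C)=CCC/C(C)=C/C[C@@]12C[C@H]3C[C@@H]4C(C)(C)CC[C@]4(C1=O)C(=O)[C@@](C(O)c1ccccc1)(C2=O)C3(C)C
F6 | step 5 | dimethyl 2-ethenyl-3,3-dimethylcyclopentane-1,1-dicarboxylate (racemic) | C=CC1C(C)(C)CCC1(C(=O)OC)C(=O)OC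
F7 | step 5 | 2,2-bis(methoxycarbonyl)-5,5-dimethylcyclopentane-1-carboxylic acid (racemic) | OC(=O)C1C(C)(C)CCC1(C(=O)OC)C(=O)OC
F8 | step 5 | 1-phenylethylammonium (1R)-2,2-bis(methoxycarbonyl)-5,5-dimethylcyclopentane-1-carboxylate (hand of the amine not drawn) | [O-]C(=O)[C@@H]1C(C)(C)CCC1(C(=O)OC)C(=O)OC.CC([NH3+])c1ccccc1
A1 | alternative 1 | 2-benzoyl-6-geranyl-6-prenyl cyclohexane-1,3,5-trione with a 2-formyl-3,3-dimethylcyclopentane spiro-fused at C3 (triketo tautomer) | CC(C)=CCC/C(C)=C/C[C@@]1(CC=C(C)C)C(=O)[C@@]2(CCC(C)(C)[C@H]2C=O)C(=O)C(C(=O)c2ccccc2)C1=O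
A2 | alternative 1 | C10-hydroxy target (one C10 epimer) | CC(C)=CCC/C(C)=C/C[C@@]12C[C@H]3[C@@H](O)[C@@H]4C(C)(C)CC[C@]4(C1=O)C(=O)[C@@](C(=O)c1ccccc1)(C2=O)C3(C)C
A3 | alternative 2 | dimethyl 2-[(tert-butyldimethylsilyloxy)methyl]-3,3-dimethylcyclopropane-1,1-dicarboxylate | COC(=O)C1(C(=O)OC)[C@H](CO[Si](C)(C)C(C)(C)C)C1(C)C
A4 | alternative 2 | 1,1-bis(methylsulfanyl)ethene | C=C(SC)SC
A5 | alternative 2 | dimethyl 2-[(tert-butyldimethylsilyloxy)methyl]-3,3-dimethyl-5,5-bis(methylsulfanyl)cyclopentane-1,1-dicarboxylate | COC(=O)C1(C(=O)OC)[C@H](CO[Si](C)(C)C(C)(C)C)C(C)(C)CC1(SC)SC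
A6 | alternative 3 | 2-diazo-4,4-dimethylcyclohexanone carrying at C3 the {(1R)-4-(tert-butyldimethylsilyloxy)-3-geranyl-6,6-dimethylcyclohex-3-en-1-yl}methyl group | CC(C)=CCC/C(C)=C/CC1=C(O[Si](C)(C)C(C)(C)C)CC(C)(C)[C@@H](C1)C[C@@H]1C(C)(C)CCC(=O)C1=[N+]=[N-]
A7 | alternative 3 | bridged 3-silyloxycyclobutanone (C3–C14, C4–C5 and temporary C3–C9 formed) | CC(C)=CCC/C(C)=C/C[C@@]12C[C@H]3C[C@@H]4C(C)(C)CC[C@]4(C1=O)[C@]2(O[Si](C)(C)C(C)(C)C)CC3(C)C
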